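**Retrosynthetic overview**
1. Target 22 ⇐ angeloylation at O3 (then C7 equilibration) of hydroxy acetate 18 ⇐ Woodward cis-acetoxy-hydroxylation of the C3=C4 alkene 15.
2. 15 ⇐ enol triflate formation and Negishi methylation at C4 of cis-decalone 11, whose ring B ketone is masked as a silyl enol ether.
3. 11 ⇐ two-carbon ring expansion of the cyclobutanone in 5 (C5–C8 cut, C8–C7 and C6–C5 made) by alkenyl addition, retro-aldol opening and Michael closure.
4. 5 ⇐ ozonolysis of 3 ⇐ enantioselective [2+2] photocycloaddition of 3-methylcyclohex-2-enone with allene.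
5. Ring order: ring A is bought (1); the cyclobutane is made in step 1; ring B is made by expanding the cyclobutanone in step 3.

Assumptions: C1–C15 in the explanations are eudesmane locants (C3 = angeloyloxy carbon, C4 = acetoxy carbon, C5/C10 = ring fusion, C7 = isopropyl carbon, C8 = ketone), β is the face of the C10 methyl, and 2-bromo-3-methylbut-1-ene is taken as a catalogue reagent.

**Step 1**
Reactants: 1 3-methylcyclohex-2-en-1-one; 2 propa-1,2-diene (allene)
Product: 3 (1S,6R)-6-methyl-8-methylidenebicyclo[4.2.0]octan-2-one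
Conditions: 2 (10 equiv, condensed), AlBr3 adduct of (S)-3,3-bis(2,3-dimethylphenyl)-1-(2,4,6-trifluorophenyl)tetrahydro-1H,3H-pyrrolo[1,2-c][1,3,2]oxazaborole (50 mol %), CH2Cl2, −75 °C, hν (366 nm)
Reagents that add atoms: none
Why: Proposed new method: binding of the chiral AlBr3–oxazaborolidine to the enone carbonyl red-shifts its absorption so that only the complex is excited at 366 nm, the aryl groups shield one face of the enone C=C, and allene bonds through its central carbon to the α-carbon (head-to-head) with cis closure enforced by the four-membered ring, which fixes quaternary C10 as (R) (the catalyst antipode is chosen to give this enantiomer); the closest known reaction type is the chiral Lewis acid-catalysed enantioselective intermolecular [2+2] photocycloaddition of cyclic enones with simple alkenes, not shown for an allene, together with the classical racemic enone–allene photocycloaddition.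

**Step 2**
Reactants: 3 (1S,6R)-6-methyl-8-methylidenebicyclo[4.2.0]octan-2-one
Product: 5 (1S,6R)-6-methylbicyclo[4.2.0]octane-2,8-dione, via spiro ozonide 4 (not isolated)
Conditions: O3, CH2Cl2, −78 °C; then PPh3, −78 °C → rt
Reagents that add atoms: ozone, [O-][O+]=O
Why: Ozonolysis cleaves the only C=C (the exocyclic methylene) to the cyclobutanone; the aprotic medium and PPh3 reduction avoid retro-Claisen opening of the strained 1,3-diketone, and no stereocentre is touched.

**Step 3**
Reactants: 5 (1S,6R)-6-methylbicyclo[4.2.0]octane-2,8-dione; 6 2-bromo-3-methylbut-1-ene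
Product: 11 (4aR,8aS)-6-[(tert-butyldimethylsilyl)oxy]-4a-methyl-7-(propan-2-yl)-3,4,4a,5,8,8a-hexahydronaphthalen-1(2H)-one, via alkenyl Grignard reagent 7 (not isolated), via cyclobutanolate 8 (not isolated), via ring-opened enolate 9 (not isolated), via ring-closed enolate 10 (not isolated)
Conditions: 6, Mg, THF, 50 °C; anhydrous CeCl3 (1.2 equiv), THF, −78 °C; then 5, −78 → 0 °C; then TBSOTf, −78 °C → rt
Reagents that add atoms: tert-butyldimethylsilyl trifluoromethanesulfonate, CC(C)(C)[Si](C)(C)OS(=O)(=O)C(F)(F)F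
Why: Proposed new method: the weakly basic, oxophilic CeCl3-modified alkenyl Grignard reagent adds to the strained, aldehyde-like cyclobutanone carbonyl from the exo face faster than it removes the C5 proton of the 1,3-diketone; cyclobutanolate 8 then fragments by strain-driven retro-aldol cleavage of C8–C5 to ring A enolate 9, which carries an α-isopropyl vinyl ketone on the C10 arm, and 6-endo-trig Michael closure by attack on the axially held arm gives the cis-fused decalin (C5 set as S, H cis to the angular methyl) as ring B enolate 10, which TBSOTf traps on oxygen so that the new ketone stays masked and C7 stays trigonal; the net result is a two-carbon ring expansion of the cyclobutanone to the ring B cyclohexanone (formal anionic 1,3-acyl shift); closest known reaction types are the retro-aldol opening of β-keto cyclobutanols (de Mayo fragmentation), organocerium addition to enolisable ketones, Michael ring closure of keto enolates onto enones and the alkoxide-accelerated 1,3-shift of vinylcyclobutanols.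

**Step 4**
Reactants: 11 (4aR,8aS)-6-[(tert-butyldimethylsilyl)oxy]-4a-methyl-7-(propan-2-yl)-3,4,4a,5,8,8a-hexahydronaphthalen-1(2H)-one
Product: 13 (4aR,8aS)-6-[(tert-butyldimethylsilyl)oxy]-4a-methyl-7-(propan-2-yl)-3,4,4a,5,8,8a-hexahydronaphthalen-1-yl trifluoromethanesulfonate, via potassium enolate 12 (not isolated)
Conditions: KN(SiMe3)2, THF, −78 °C; then PhNTf2, −78 → 0 °C
Reagents that add atoms: N-phenylbis(trifluoromethanesulfonimide), O=S(=O)(N(c1ccccc1)S(=O)(=O)C(F)(F)F)C(F)(F)F
Why: Kinetic deprotonation by the bulky amide removes a C3 proton (the only unhindered α-CH2; C5 is a ring-fusion methine and the ring B carbonyl is masked) and O-sulfonylation of the enolate gives the enol triflate; C5 is not epimerised because deprotonation is irreversible at −78 °C.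

**Step 5**
Reactants: 13 (4aR,8aS)-6-[(tert-butyldimethylsilyl)oxy]-4a-methyl-7-(propan-2-yl)-3,4,4a,5,8,8a-hexahydronaphthalen-1-yl trifluoromethanesulfonate
Product: 15 (3RS,4aS,8aR)-5,8a-dimethyl-3-(propan-2-yl)-3,4,4a,7,8,8a-hexahydronaphthalen-2(1H)-one, via methylated silyl enol ether 14 (not isolated)
Conditions: MeZnCl, Pd(PPh3)4 (5 mol %), THF, 50 °C; then 1 M HCl, THF, 0 °C → rt
Reagents that add atoms: methylzinc chloride, C[Zn]Cl
Why: Negishi cross-coupling of the enol triflate installs the C4 methyl without touching the silyl enol ether, and dilute acid then unmasks the ring B ketone; C7 is protonated unselectively, which is harmless because this ketone α-centre is equilibrated at the end of step 7.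

**Step 6**
Reactants: 15 (3RS,4aS,8aR)-5,8a-dimethyl-3-(propan-2-yl)-3,4,4a,7,8,8a-hexahydronaphthalen-2(1H)-one
Product: 18 (1S,2R,4aR,7RS,8aS)-2-hydroxy-1,4a-dimethyl-6-oxo-7-(propan-2-yl)decahydronaphthalen-1-yl acetate, via iodoacetate 16 (not isolated), via acetoxonium acetate 17 (not isolated)
Conditions: I2, AgOAc, AcOH, rt; then H2O, 95 °C
Reagents that add atoms: silver acetate, CC(=O)[O-].[Ag+]; water, O
Why: Woodward cis-hydroxylation: electrophilic iodine adds at C3 on the exposed β face (ring B is folded under the α face), acetate opens at tertiary C4 from the α face (Markovnikov, anti) to trans-diaxial 16, the C4 acetate then displaces the axial iodide from the α face (silver-assisted neighbouring-group participation) to give the cis-α acetoxonium ion 17, and water opens it to the axial tertiary acetate and the equatorial secondary alcohol, which sets C3 (R) and C4 (S).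

**Step 7**
Reactants: 18 (1S,2R,4aR,7RS,8aS)-2-hydroxy-1,4a-dimethyl-6-oxo-7-(propan-2-yl)decahydronaphthalen-1-yl acetate; 19 angelic acid [(2Z)-2-methylbut-2-enoic acid]
Product: 22 (1S,2R,4aR,7R,8aS)-1-(acetyloxy)-1,4a-dimethyl-6-oxo-7-(propan-2-yl)decahydronaphthalen-2-yl (2Z)-2-methylbut-2-enoate, via mixed anhydride 20 (not isolated), via C7-epimeric angelate 21 (not isolated)
Conditions: 19, 2,4,6-trichlorobenzoyl chloride, Et3N, toluene, rt; then 18, 80 °C; aqueous work-up; then TsOH·H2O (10 mol %), CH2Cl2, rt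
Reagents that add atoms: none
Why: Mixed-anhydride (Yamaguchi-type) esterification without a nucleophilic catalyst acylates the only free hydroxyl and keeps the Z geometry; acid-catalysed enolisation of the ring B ketone then equilibrates C7, the only epimerisable centre, to the (R) epimer, which alone holds the isopropyl group equatorial in the ring A chair that has 4-CH3 and 3-OAng equatorial (the other chair has syn-diaxial CH3/CH3 and an axial angelate).

**Compound list**
1 | 3-methylcyclohex-2-en-1-one | CC1=CC(=O)CCC1 | starting material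
2 | propa-1,2-diene (allene) | C=C=C | starting material
3 | (1S,6R)-6-methyl-8-methylidenebicyclo[4.2.0]octan-2-one | C1CC[C@]2(C)CC(=C)[C@@H]2C1=O | intermediate
4 | spiro ozonide of 3, (1S,6R)-6-methylspiro[bicyclo[4.2.0]octane-8,3'-[1,2,4]trioxolan]-2-one (both epimers at the spiro carbon) | C1CC[C@]2(C)CC3(OOCO3)[C@@H]2C1=O | intermediate
5 | (1S,6R)-6-methylbicyclo[4.2.0]octane-2,8-dione | C1CC[C@]2(C)CC(=O)[C@@H]2C1=O | intermediate
6 | 2-bromo-3-methylbut-1-ene | CC(C)C(Br)=C | starting material
7 | (3-methylbut-1-en-2-yl)magnesium bromide | CC(C)C(=C)[Mg]Br | intermediate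
8 | bromomagnesium (1R,6R,8S)-6-methyl-8-(3-methylbut-1-en-2-yl)-2-oxobicyclo[4.2.0]octan-8-olate (alkenyl on the exo face) | C1CC[C@]2(C)C[C@@](O[Mg]Br)(C(=C)C(C)C)[C@@H]2C1=O | intermediate
9 | bromomagnesium (3R)-3-methyl-3-(4-methyl-3-methylidene-2-oxopentyl)cyclohex-1-en-1-olate | C1CC[C@](C)(CC(=O)C(=C)C(C)C)C=C1O[Mg]Br | intermediate
10 | bromomagnesium (4aS,8aR)-8a-methyl-5-oxo-3-(propan-2-yl)-1,4,4a,5,6,7,8,8a-octahydronaphthalen-2-olate (cis-fused) | C1CC[C@]2(C)CC(O[Mg]Br)=C(C(C)C)C[C@@H]2C1=O | intermediate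
11 | (4aR,8aS)-6-[(tert-butyldimethylsilyl)oxy]-4a-methyl-7-(propan-2-yl)-3,4,4a,5,8,8a-hexahydronaphthalen-1(2H)-one | C1CC[C@]2(C)CC(O[Si](C)(C)C(C)(C)C)=C(C(C)C)C[C@@H]2C1=O | intermediate
12 | potassium (4aR,8aS)-6-[(tert-butyldimethylsilyl)oxy]-4a-methyl-7-(propan-2-yl)-3,4,4a,5,8,8a-hexahydronaphthalen-1-olate | [K]OC1=CCC[C@]2(C)CC(O[Si](C)(C)C(C)(C)C)=C(C(C)C)C[C@@H]21 | intermediate
13 | (4aR,8aS)-6-[(tert-butyldimethylsilyl)oxy]-4a-methyl-7-(propan-2-yl)-3,4,4a,5,8,8a-hexahydronaphthalen-1-yl trifluoromethanesulfonate | O=S(=O)(OC1=CCC[C@]2(C)CC(O[Si](C)(C)C(C)(C)C)=C(C(C)C)C[C@@H]21)C(F)(F)F | intermediate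
14 | tert-butyl{[(4aS,8aR)-5,8a-dimethyl-3-(propan-2-yl)-1,4,4a,7,8,8a-hexahydronaphthalen-2-yl]oxy}dimethylsilane | CC1=CCC[C@]2(C)CC(O[Si](C)(C)C(C)(C)C)=C(C(C)C)C[C@@H]21 | intermediate
15 | (3RS,4aS,8aR)-5,8a-dimethyl-3-(propan-2-yl)-3,4,4a,7,8,8a-hexahydronaphthalen-2(1H)-one (cis-fused; both epimers at the isopropyl carbon) | CC1=CCC[C@]2(C)CC(=O)C(C(C)C)C[C@@H]21 | intermediate
16 | (1S,2S,4aR,7RS,8aS)-2-iodo-1,4a-dimethyl-6-oxo-7-(propan-2-yl)decahydronaphthalen-1-yl acetate (3β-iodo, 4α-acetoxy, trans-diaxial) | I[C@H]1CC[C@]2(C)CC(=O)C(C(C)C)C[C@@H]2[C@]1(C)OC(C)=O | intermediate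
17 | acetoxonium acetate: 2-methyl-1,3-dioxolan-2-ylium ion cis-fused across C3–C4 on the α face of the decalin (4-CH3 β, C7 both epimers), acetate counter-ion | CC1=[O+][C@@H]2CC[C@]3(C)CC(=O)C(C(C)C)C[C@@H]3[C@]2(C)O1.CC(=O)[O-] | intermediate
18 | (1S,2R,4aR,7RS,8aS)-2-hydroxy-1,4a-dimethyl-6-oxo-7-(propan-2-yl)decahydronaphthalen-1-yl acetate | O[C@@H]1CC[C@]2(C)CC(=O)C(C(C)C)C[C@@H]2[C@]1(C)OC(C)=O | intermediate
19 | angelic acid, (2Z)-2-methylbut-2-enoic acid | C/C=C(/C)C(=O)O | starting material
20 | (2Z)-2-methylbut-2-enoic 2,4,6-trichlorobenzoic anhydride | C/C=C(/C)C(=O)OC(=O)c1c(Cl)cc(Cl)cc1Cl | intermediate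
21 | (1S,2R,4aR,7RS,8aS)-1-(acetyloxy)-1,4a-dimethyl-6-oxo-7-(propan-2-yl)decahydronaphthalen-2-yl (2Z)-2-methylbut-2-enoate | C/C=C(/C)C(=O)O[C@@H]1CC[C@]2(C)CC(=O)C(C(C)C)C[C@@H]2[C@]1(C)OC(C)=O | intermediate
22 | (1S,2R,4aR,7R,8aS)-1-(acetyloxy)-1,4a-dimethyl-6-oxo-7-(propan-2-yl)decahydronaphthalen-2-yl (2Z)-2-methylbut-2-enoate (CNP0322180.1) | C/C=C(/C)C(=O)O[C@@H]1CC[C@]2(C)CC(=O)[C@@H](C(C)C)C[C@@H]2[C@]1(C)OC(C)=O | target

**Step count and risks**
Total step count: 7. Longest linear sequence: 7 steps (1 → 22); 2, 6 and 19 are bought and enter in steps 1, 3 and 7.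

The three steps most likely to fail:

Step 1 (proposed new method). The enantioselectivity and the head-to-head regiochemistry with allene under the chiral Lewis acid are untested. The fallback sets out from 1 and 2 and comes back at 3, using known chemistry. Uncatalysed irradiation (hν 350 nm, Pyrex, THF, −78 °C) gives racemic cis-6-methyl-8-methylidenebicyclo[4.2.0]octan-2-one F1. Ketalisation with (2R,3R)-butane-2,3-diol (PPTS, benzene, reflux, water separator) gives two diastereomers, the (2R,3R)-butane-2,3-diyl ketal of 3 F2 and the (2R,3R)-butane-2,3-diyl ketal of the enantiomer of 3 F3, which are separated by chromatography. Hydrolysis of F2 (PPTS, acetone/H2O) returns 3.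

Step 3 (proposed new method). The organometallic may deprotonate C5 of the 1,3-diketone instead of adding, and the cascade may stall at 8 or 9. The fallback sets out from 3 and comes back at 11, using known chemistry in which the ring A ketone is masked while the alkenyl group is added. Ethylene glycol with PPTS gives the ethylene ketal of 3 F4. Ozonolysis (O3, then PPh3) gives the cyclobutanone ketal F5. Addition of 7 with CeCl3 (THF, −78 °C) gives the tertiary cyclobutanol ketal F6. PPTS in wet acetone releases (1R,6R,8S)-8-hydroxy-6-methyl-8-(3-methylbut-1-en-2-yl)bicyclo[4.2.0]octan-2-one F7. KN(SiMe3)2 (THF, −78 → 0 °C) forms the alkoxide, which undergoes the retro-aldol opening and Michael closure, and TBSOTf then gives 11.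

Step 6. The face of iodine attack depends on the conformation of the flexible cis-octalin, and the monoacetate can migrate to the secondary oxygen. The fallback sets out from 15 and comes back at 18. mCPBA with NaHCO3 (CH2Cl2, 0 °C) gives the 3β,4β-epoxide of 15 F8. AcOH with NaOAc (60 °C) opens it at tertiary C4 with inversion to the trans-diaxial 3β-hydroxy-4α-acetate F9. Dess–Martin periodinane gives the 3-oxo-4α-acetate F10. Zn(BH4)2 (Et2O, −20 °C) delivers hydride axially from the β face, the α face being blocked by the axial acetate, to give 18.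

**Further compounds**
F1 | step 1 | racemic cis-6-methyl-8-methylidenebicyclo[4.2.0]octan-2-one (3 plus its enantiomer) | C1CCC2(C)CC(=C)C2C1=O
F2 | step 1 | (2R,3R)-butane-2,3-diyl ketal of 3 at the ring A carbonyl | C[C@H]1OC2(CCC[C@]3(C)CC(=C)[C@H]23)O[C@@H]1C
F3 | step 1 | (2R,3R)-butane-2,3-diyl ketal of the enantiomer of 3 | C[C@H]1OC2(CCC[C@@]3(C)CC(=C)[C@@H]23)O[C@@H]1C
F4 | step 3 | ethylene ketal of 3 at the ring A carbonyl | C1CC[C@]2(C)CC(=C)[C@@H]2C13OCCO3
F5 | step 3 | ethylene ketal of 5 at the ring A carbonyl (cyclobutanone free) | C1CC[C@]2(C)CC(=O)[C@@H]2C13OCCO3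
F6 | step 3 | tertiary cyclobutanol from exo-face addition of 3-methylbut-1-en-2-yl to the cyclobutanone of F5 | C1CC[C@]2(C)C[C@@](O)(C(=C)C(C)C)[C@@H]2C13OCCO3
F7 | step 3 | (1R,6R,8S)-8-hydroxy-6-methyl-8-(3-methylbut-1-en-2-yl)bicyclo[4.2.0]octan-2-one | C1CC[C@]2(C)C[C@@](O)(C(=C)C(C)C)[C@@H]2C1=O
F8 | step 6 | 3β,4β-epoxide of 15 (C7 both epimers) | O1[C@H]2CC[C@]3(C)CC(=O)C(C(C)C)C[C@@H]3[C@@]12C
F9 | step 6 | 3β-hydroxy-4α-acetoxy-4β-methyl trans-diaxial hydroxy acetate (C3 epimer of 18) | O[C@H]1CC[C@]2(C)CC(=O)C(C(C)C)C[C@@H]2[C@]1(C)OC(C)=O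
F10 | step 6 | 3-oxo-4α-acetoxy-4β-methyl keto acetate (18 oxidised at C3) | O=C1CC[C@]2(C)CC(=O)C(C(C)C)C[C@@H]2[C@]1(C)OC(C)=O
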